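**Plan**

- Retrosynthesis: the C7 tert-butyl ether is cleaved last; ring C is cut at O1–C2 and C2–C3 (one-carbon insertion into a 2-hydroxydeoxybenzoin); ring A is cut at C5–C6, C4a–C8a and C8–C8a into an alkenyl(methoxy)carbene chromium complex, a terminal ynone and one CO ligand.
- In ring A the C6 methoxy is para to the C8a oxygen and the acyl carbon sits on C4a next to C8a, which is the pattern a carbene benzannulation delivers (carbene carbon → C6, vinyl α-carbon → C7, vinyl CH2 → C8, CO → C8a, alkyne CH → C5, acyl-bearing alkyne carbon → C4a).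
- Forward: the carbene complex and the ynone (which carries C3, C4 and ring B) are made separately; ring A is formed first with its three oxygens differentiated, ring C second, and the C7 hydroxyl is freed at the end.
- Stereochemistry: the target has no stereocenter and no stereogenic double bond, so nothing has to be set.

Key step: step 4

Remark on the chemistry: the η6 bond of the chromium arene complexes is written in SMILES as a dot between arene and Cr(CO)3, and enaminone 13 is drawn as its E isomer, a geometry that is lost on ring closure.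

**Route**

Step 1
Reactants: 1 tert-butyl vinyl ether; 2 chromium hexacarbonyl Cr(CO)6
Product: 5 pentacarbonyl{[1-(tert-butoxy)vinyl](methoxy)carbene}chromium, via 1-(tert-butoxy)vinyllithium 3 (not isolated), via lithium acylchromate 4 (not isolated)
Conditions: 1 (1.3 equiv), t-BuLi (1.0 equiv, pentane), THF, −78 → 0 °C; add to 2 in Et2O, −78 °C → rt; evaporate; Me3OBF4, dry CH2Cl2, 0 °C; rapid filtration through silica under Ar
Reagents that add atoms: trimethyloxonium tetrafluoroborate Me3OBF4, C[O+](C)C.F[B-](F)(F)F
Why: Fischer carbene synthesis, in which α-lithiation of the alkyl vinyl ether gives a vinyllithium that adds to a carbonyl ligand of Cr(CO)6 and the acylate is O-methylated by the oxonium salt under anhydrous conditions that spare the enol ether, as known for 1-ethoxyvinyl and dihydropyranyl analogues.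

Step 2
Reactants: 6 (3,4,5-trimethoxyphenyl)acetic acid
Product: 8 N-methoxy-N-methyl-2-(3,4,5-trimethoxyphenyl)acetamide, via acyl imidazolide 7 (not isolated)
Conditions: CDI, CH2Cl2, rt; then MeNHOMe·HCl, rt
Reagents that add atoms: N,O-dimethylhydroxylamine hydrochloride, CNOC.Cl
Why: Activation of the acid as its acyl imidazolide and aminolysis by the hydroxylamine is a standard amide coupling that needs no added base and leaves the benzylic CH2 untouched.

Step 3
Reactants: 8 N-methoxy-N-methyl-2-(3,4,5-trimethoxyphenyl)acetamide
Product: 10 1-(3,4,5-trimethoxyphenyl)but-3-yn-2-one, via bromomagnesium hemiaminal adduct 9 (not isolated)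
Conditions: HC≡CMgBr (2.5 equiv, THF), THF, 0 °C → rt; inverse quench into cold 1 M HCl; used promptly
Reagents that add atoms: ethynylmagnesium bromide HC≡CMgBr, C#C[Mg]Br
Why: Weinreb ketone synthesis, in which the Grignard reagent adds only once because the magnesium chelate 9 persists until the quench, and the cold acid protonates the released N,O-dimethylhydroxylamine before it can add in conjugate fashion to the terminal ynone.

Step 4
Reactants: 5 pentacarbonyl{[1-(tert-butoxy)vinyl](methoxy)carbene}chromium; 10 1-(3,4,5-trimethoxyphenyl)but-3-yn-2-one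
Product: 12 1-[4-(tert-butoxy)-2-hydroxy-5-methoxyphenyl]-2-(3,4,5-trimethoxyphenyl)ethanone, via Cr(CO)3 arene complex 11 (not isolated)
Conditions: 10 (1.5 equiv), degassed THF, 50 °C, Ar; then air, Et2O, daylight, rt
Reagents that add atoms: none
Why: Dötz benzannulation: thermal loss of a cis CO ligand from 5 frees a site on zerovalent chromium, the alkyne of 10 inserts into the Cr=C bond to give an η1,η3-vinylcarbene, a CO ligand inserts to give a chromium-bound dienylketene, and ring A closes by a thermal six-electron electrocyclization of that ketene (C8–C8a bond), after which enolization gives the phenol as its Cr(CO)3 complex 11 and air removes the metal. The closest known reactions are benzannulations of alkenyl(methoxy)carbene complexes of chromium, 1-alkoxyalkenyl ones among them, with terminal alkynes, including alkynes that carry ketone or ester groups. No stereocenter is created. The one selectivity needed is the direction of alkyne insertion, with the unsubstituted alkyne carbon bonded to the carbene carbon (C5–C6) and the acyl-bearing carbon bonded to the inserted CO (C4a–C8a); the terminal alkyne secures it, because the position next to the former carbene carbon in the vinylcarbene intermediate is pressed against a cis CO ligand and is taken by hydrogen. Phenol formation is favoured over cyclopentannulation or furan formation by the choice of chromium, an alkenyl rather than aryl carbene and THF at moderate temperature, and the carbene carbon, the vinyl α-carbon and the CO ligand deliver the C6 methoxy, the C7 tert-butoxy and the free C8a hydroxyl already differentiated.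

Step 5
Reactants: 12 1-[4-(tert-butoxy)-2-hydroxy-5-methoxyphenyl]-2-(3,4,5-trimethoxyphenyl)ethanone
Product: 14 7-(tert-butoxy)-6-methoxy-3-(3,4,5-trimethoxyphenyl)-4H-chromen-4-one, via enaminone 13 (not isolated)
Conditions: DMF-DMA (3 equiv), toluene, 90 °C
Reagents that add atoms: N,N-dimethylformamide dimethyl acetal, COC(OC)N(C)C
Why: Condensation of the activated benzylic methylene with the amide acetal gives enaminone 13, whose chelated phenol adds to the enamine carbon (6-endo-trig) and expels dimethylamine, the standard deoxybenzoin-to-isoflavone closure, run under neutral conditions that keep the tert-butyl ether so that no free 7-hydroxyl meets the methylating acetal.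

Step 6
Reactants: 14 7-(tert-butoxy)-6-methoxy-3-(3,4,5-trimethoxyphenyl)-4H-chromen-4-one
Product: 15 7-hydroxy-6-methoxy-3-(3,4,5-trimethoxyphenyl)-4H-chromen-4-one
Conditions: TFA/CH2Cl2 (1:4), 0 °C → rt
Reagents that add atoms: none
Why: Acidolysis of the aryl tert-butyl ether through the tert-butyl cation, lost as isobutene, is fast at room temperature, while the aryl methyl ethers and the chromone are inert to TFA.

**Compound list**

1 | tert-butyl vinyl ether | C=COC(C)(C)C | starting material
2 | chromium hexacarbonyl Cr(CO)6 | O=C=[Cr](=C=O)(=C=O)(=C=O)(=C=O)=C=O | starting material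
3 | 1-(tert-butoxy)vinyllithium | [Li]C(=C)OC(C)(C)C | intermediate
4 | lithium pentacarbonyl[2-(tert-butoxy)acryloyl]chromate, Li[(CO)5CrC(O)C(Ot-Bu)=CH2] | [Li+].[O-]C(C(=C)OC(C)(C)C)=[Cr](=C=O)(=C=O)(=C=O)(=C=O)=C=O | intermediate
5 | pentacarbonyl{[1-(tert-butoxy)vinyl](methoxy)carbene}chromium, (CO)5Cr=C(OMe)C(Ot-Bu)=CH2 | COC(C(=C)OC(C)(C)C)=[Cr](=C=O)(=C=O)(=C=O)(=C=O)=C=O | intermediate
6 | (3,4,5-trimethoxyphenyl)acetic acid | COc1cc(CC(=O)O)cc(OC)c1OC | starting material
7 | 1-[(3,4,5-trimethoxyphenyl)acetyl]-1H-imidazole | COc1cc(CC(=O)n2ccnc2)cc(OC)c1OC | intermediate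
8 | N-methoxy-N-methyl-2-(3,4,5-trimethoxyphenyl)acetamide | COc1cc(CC(=O)N(C)OC)cc(OC)c1OC | intermediate
9 | bromomagnesium 2-[methoxy(methyl)amino]-1-(3,4,5-trimethoxyphenyl)but-3-yn-2-olate (racemic hemiaminal chelate) | COc1cc(CC(O[Mg]Br)(C#C)N(C)OC)cc(OC)c1OC | intermediate
10 | 1-(3,4,5-trimethoxyphenyl)but-3-yn-2-one | C#CC(=O)Cc1cc(OC)c(OC)c(OC)c1 | intermediate
11 | tricarbonyl(η6-arene)chromium complex of 12, Cr(CO)3 bound to ring A | COc1cc(C(=O)Cc2cc(OC)c(OC)c(OC)c2)c(O)cc1OC(C)(C)C.O=C=[Cr](=C=O)=C=O | intermediate
12 | 1-[4-(tert-butoxy)-2-hydroxy-5-methoxyphenyl]-2-(3,4,5-trimethoxyphenyl)ethanone | COc1cc(C(=O)Cc2cc(OC)c(OC)c(OC)c2)c(O)cc1OC(C)(C)C | intermediate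
13 | (E)-1-[4-(tert-butoxy)-2-hydroxy-5-methoxyphenyl]-3-(dimethylamino)-2-(3,4,5-trimethoxyphenyl)prop-2-en-1-one | COc1cc(C(=O)/C(=C/N(C)C)c2cc(OC)c(OC)c(OC)c2)c(O)cc1OC(C)(C)C | intermediate
14 | 7-(tert-butoxy)-6-methoxy-3-(3,4,5-trimethoxyphenyl)-4H-chromen-4-one | COc1cc2c(=O)c(-c3cc(OC)c(OC)c(OC)c3)coc2cc1OC(C)(C)C | intermediate
15 | 7-hydroxy-6-methoxy-3-(3,4,5-trimethoxyphenyl)-4H-chromen-4-one | COc1cc2c(=O)c(-c3cc(OC)c(OC)c(OC)c3)coc2cc1O | target

**Step count**

Total: 6 steps. Longest linear sequence: 5 steps (6 → 8 → 10 → 12 → 14 → 15); the carbene branch (1 + 2 → 5) joins at step 4.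

**Steps most likely to fail**

1. Step 4. The conjugated carbonyl may bias alkyne insertion electronically against the steric preference, or the ketone may intercept the chromium-bound ketene before electrocyclization, so that ring A forms with the wrong substitution or not at all. The fallback keeps the benzannulation but runs it at the alcohol oxidation level. It sets out from 10: reduction with NaBH4 and CeCl3·7H2O in MeOH at −20 °C (Luche reduction) should give racemic 1-(3,4,5-trimethoxyphenyl)but-3-yn-2-ol F1. Silylation with TBSCl and imidazole in DMF should give racemic 2-(tert-butyldimethylsilyloxy)-1-(3,4,5-trimethoxyphenyl)but-3-yne F2, a non-conjugated terminal alkyne with a branched propargylic group, for which steric control alone decides the insertion. Heating F2 with 5 in THF at 50 °C should give the tricarbonylchromium arene complex F3 and, after exposure to air, 5-(tert-butoxy)-2-[1-(tert-butyldimethylsilyloxy)-2-(3,4,5-trimethoxyphenyl)ethyl]-4-methoxyphenol F4. Desilylation with Bu4NF in THF at 0 °C should give 5-(tert-butoxy)-2-[1-hydroxy-2-(3,4,5-trimethoxyphenyl)ethyl]-4-methoxyphenol F5, and oxidation of this activated benzylic alcohol with MnO2 in CH2Cl2 should bring the route back at 12.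

2. Step 1. O-Methylation of the lithium acylate may stay incomplete and the electron-rich enol-ether carbene complex may break down during purification on silica. The fallback goes through a purified acylate salt and an acyloxycarbene. It sets out from 4: the crude salt is taken up in degassed water and treated with Me4NBr to precipitate tetramethylammonium pentacarbonyl[2-(tert-butoxy)acryloyl]chromate F6, which can be recrystallized and stored. Acetyl bromide in CH2Cl2 at −40 °C should convert it into pentacarbonyl{acetoxy[1-(tert-butoxy)vinyl]carbene}chromium F7, which is not isolated; addition of methanol at −40 → 0 °C should exchange acetate for methoxide and return the route at 5, obtained by crystallization from pentane.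

3. Step 3. The liberated N,O-dimethylhydroxylamine may add in conjugate fashion to the terminal ynone during the quench, and the unprotected ynone may degrade on concentration. The fallback makes the ynone with a silyl cap and uncaps it under near-neutral conditions. It sets out from 8: Me3SiC≡CLi (from trimethylsilylacetylene and n-BuLi) in THF at −78 → 0 °C should give the lithium hemiaminal adduct lithium 2-[methoxy(methyl)amino]-1-(3,4,5-trimethoxyphenyl)-4-(trimethylsilyl)but-3-yn-2-olate F8 and, after quench with aqueous NH4Cl, 1-(3,4,5-trimethoxyphenyl)-4-(trimethylsilyl)but-3-yn-2-one F9, which is hindered at the β-carbon and can be chromatographed. Desilylation with dilute aqueous Na2B4O7 in MeOH at rt should return the route at 10.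

**Further compounds**

F1 | step 4 | racemic 1-(3,4,5-trimethoxyphenyl)but-3-yn-2-ol | C#CC(O)Cc1cc(OC)c(OC)c(OC)c1
F2 | step 4 | racemic 2-(tert-butyldimethylsilyloxy)-1-(3,4,5-trimethoxyphenyl)but-3-yne | C#CC(O[Si](C)(C)C(C)(C)C)Cc1cc(OC)c(OC)c(OC)c1
F3 | step 4 | tricarbonyl(η6-arene)chromium complex of F4, Cr(CO)3 bound to the phenol ring | COc1cc(C(O[Si](C)(C)C(C)(C)C)Cc2cc(OC)c(OC)c(OC)c2)c(O)cc1OC(C)(C)C.O=C=[Cr](=C=O)=C=O
F4 | step 4 | racemic 5-(tert-butoxy)-2-[1-(tert-butyldimethylsilyloxy)-2-(3,4,5-trimethoxyphenyl)ethyl]-4-methoxyphenol | COc1cc(C(O[Si](C)(C)C(C)(C)C)Cc2cc(OC)c(OC)c(OC)c2)c(O)cc1OC(C)(C)C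
F5 | step 4 | racemic 5-(tert-butoxy)-2-[1-hydroxy-2-(3,4,5-trimethoxyphenyl)ethyl]-4-methoxyphenol | COc1cc(C(O)Cc2cc(OC)c(OC)c(OC)c2)c(O)cc1OC(C)(C)C
F6 | step 1 | tetramethylammonium pentacarbonyl[2-(tert-butoxy)acryloyl]chromate | C[N+](C)(C)C.[O-]C(C(=C)OC(C)(C)C)=[Cr](=C=O)(=C=O)(=C=O)(=C=O)=C=O
F7 | step 1 | pentacarbonyl{acetoxy[1-(tert-butoxy)vinyl]carbene}chromium | CC(=O)OC(C(=C)OC(C)(C)C)=[Cr](=C=O)(=C=O)(=C=O)(=C=O)=C=O
F8 | step 3 | lithium 2-[methoxy(methyl)amino]-1-(3,4,5-trimethoxyphenyl)-4-(trimethylsilyl)but-3-yn-2-olate (racemic) | COc1cc(CC(O[Li])(C#C[Si](C)(C)C)N(C)OC)cc(OC)c1OC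
F9 | step 3 | 1-(3,4,5-trimethoxyphenyl)-4-(trimethylsilyl)but-3-yn-2-one | C[Si](C)(C)C#CC(=O)Cc1cc(OC)c(OC)c(OC)c1
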